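**Retrosynthetic overview**

1. The target is reached by hydrogenolysis of its octabenzyl ether; all eight phenols travel as benzyl ethers.
2. Ring C of the flavanone (O1–C2–C3–C4–C4a–C8a) comes from one-carbon ring expansion of the five-membered oxygen ring of a 1a-aryl-6b-siloxy-cyclopropa[b]benzofuran: fluoride frees the C6b alkoxide, the shared C1a–C6b bond breaks, the cyclopropane CH2 becomes C3, C6b becomes the C4 ketone and C1a becomes C2.
3. Enabling feature: C2 of ring C is benzylic to ring B and bound to O1, and it sits β to the ring A aryl ketone carbon C4; a CH2-bridged cyclopropanolate across C2–C4 therefore opens only towards C2, and protonation there with inversion relays the cyclopropane configuration to C2.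
4. The biaryl bond C6′ (ring B)–C8″ (luteolin) is made by Suzuki coupling at the cyclopropane stage, where both stereocentres are locked and base-stable; luteolin is bought and functionalised at C8 (benzylation, iodination, borylation).
5. The cyclopropane comes from enantioselective zinc-carbenoid CH2 transfer to a 2-aryl-3-siloxybenzofuran, itself from Friedel–Crafts closure of an aryloxy(aryl)acetic acid (α-bromo arylacetate + 3,5-bis(benzyloxy)phenol); ring order: furanone ring, cyclopropane, then ring C by expansion.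

Key step: step 13

Remark: the C6′–C8″ biaryl axis has three ortho substituents but no descriptor in the target; it is taken as not configurationally fixed and no axial control is attempted.
Remark: which antipode of the Boc-Val-Pro-OMe ligand (L,L or D,D) gives the (1aS,6bS) cyclopropane cannot be read from precedent on this substrate; it is to be fixed in the first run, both antipodes being accessible.
Remark: 3,5-bis(benzyloxy)phenol and luteolin are taken as catalogue compounds.

**Route**

Step 1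
Reactants: 1 3,4-dihydroxyphenylacetic acid
Product: 2 benzyl 2-[3,4-bis(benzyloxy)phenyl]acetate
Conditions: BnBr (3.5 equiv), K2CO3, DMF, 60 °C
Reagents that add atoms: benzyl bromide, BrCc1ccccc1
Why: Exhaustive O-alkylation (Williamson ether synthesis plus carboxylate alkylation) should benzylate both phenols and the acid in one pot, giving an ester that can be enolised later.

Step 2
Reactants: 2 benzyl 2-[3,4-bis(benzyloxy)phenyl]acetate
Product: 3 benzyl 2-[4,5-bis(benzyloxy)-2-bromophenyl]acetate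
Conditions: NBS, MeCN, 0 °C → rt
Reagents that add atoms: N-bromosuccinimide, O=C1CCC(=O)N1Br
Why: Electrophilic aromatic bromination should go para to the 3-benzyloxy group and ortho to the CH2 side chain, the usual outcome for 3,4-dialkoxyphenylacetic acid derivatives.

Step 3
Reactants: 3 benzyl 2-[4,5-bis(benzyloxy)-2-bromophenyl]acetate
Product: 5 benzyl 2-bromo-2-[4,5-bis(benzyloxy)-2-bromophenyl]acetate (racemic), via lithium enolate 4 (not isolated)
Conditions: LiHMDS, THF, −78 °C; then NBS, −78 °C; AcOH quench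
Reagents that add atoms: N-bromosuccinimide, O=C1CCC(=O)N1Br
Why: Ester enolate halogenation: the benzylic ester is deprotonated cleanly at −78 °C and the enolate is brominated faster than it condenses; no stereocontrol is needed because this centre becomes sp2 in step 7.

Step 4
Reactants: 5 benzyl 2-bromo-2-[4,5-bis(benzyloxy)-2-bromophenyl]acetate; 6 3,5-bis(benzyloxy)phenol
Product: 7 benzyl 2-[4,5-bis(benzyloxy)-2-bromophenyl]-2-[3,5-bis(benzyloxy)phenoxy]acetate (racemic)
Conditions: K2CO3, acetone, 50 °C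
Reagents that add atoms: none
Why: Williamson ether synthesis (SN2) of the phenoxide on the doubly activated secondary α-bromo ester; phenols of this type are O-alkylated under K2CO3 in acetone.

Step 5
Reactants: 7 benzyl 2-[4,5-bis(benzyloxy)-2-bromophenyl]-2-[3,5-bis(benzyloxy)phenoxy]acetate
Product: 8 2-[4,5-bis(benzyloxy)-2-bromophenyl]-2-[3,5-bis(benzyloxy)phenoxy]acetic acid (racemic)
Conditions: LiOH, THF/MeOH/H2O, rt; then 1 M HCl
Reagents that add atoms: lithium hydroxide, [Li+].[OH-]
Why: Saponification of the benzyl ester (acyl substitution by hydroxide) leaves the benzyl ethers and the aryl bromide untouched.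

Step 6
Reactants: 8 2-[4,5-bis(benzyloxy)-2-bromophenyl]-2-[3,5-bis(benzyloxy)phenoxy]acetic acid
Product: 10 4,6-bis(benzyloxy)-2-[4,5-bis(benzyloxy)-2-bromophenyl]-1-benzofuran-3(2H)-one (racemic; used crude under argon), via mixed trifluoroacetic anhydride 9 (not isolated)
Conditions: (CF3CO)2O, CH2Cl2, 0 °C → rt; aq. NaHCO3 work-up
Reagents that add atoms: none
Why: Intramolecular Friedel–Crafts acylation through the mixed anhydride: the phloroglucinol-type ring is attacked at either of its two equivalent positions ortho to the ether oxygen, closing the furanone ring without a free acylium ion (which could lose CO) and without cleaving benzyl ethers.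

Step 7
Reactants: 10 4,6-bis(benzyloxy)-2-[4,5-bis(benzyloxy)-2-bromophenyl]-1-benzofuran-3(2H)-one
Product: 11 {[4,6-bis(benzyloxy)-2-(4,5-bis(benzyloxy)-2-bromophenyl)-1-benzofuran-3-yl]oxy}(tert-butyl)dimethylsilane
Conditions: TBSOTf, Et3N, CH2Cl2, 0 °C
Reagents that add atoms: tert-butyldimethylsilyl trifluoromethanesulfonate, CC(C)(C)[Si](C)(C)OS(=O)(=O)C(F)(F)F
Why: Silyl enol ether formation is driven to oxygen by aromatisation to the benzofuran and removes both the labile C2 centre and the air-sensitive ketone.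

Step 8
Reactants: 11 {[4,6-bis(benzyloxy)-2-(4,5-bis(benzyloxy)-2-bromophenyl)-1-benzofuran-3-yl]oxy}(tert-butyl)dimethylsilane
Product: 12 (1aS,6bS)-4,6-bis(benzyloxy)-1a-[4,5-bis(benzyloxy)-2-bromophenyl]-6b-[(tert-butyldimethylsilyl)oxy]-1a,6b-dihydro-1H-cyclopropa[b][1]benzofuran
Conditions: Et2Zn, CH2I2, Boc-Val-Pro-OMe (25 mol %, antipode as in the remark), CH2Cl2, −40 → 0 °C
Reagents that add atoms: diiodomethane, ICI
Why: Proposed new method: the electron-rich, fully substituted C2=C3 enol ether bond of the 3-siloxybenzofuran should take up CH2 from Zn(CH2I)2 in the concerted butterfly transition state (syn addition, cis-fused by necessity), the zinc-bound dipeptide shielding one enantiotopic face so that both stereocentres (C1a and C6b) are set together by the catalyst; the closest known reaction type is the dipeptide-catalysed asymmetric Simmons–Smith cyclopropanation of trisubstituted aryl silyl enol ethers, together with the ligand-free Et2Zn/CH2I2 cyclopropanation of tetrasubstituted silyl enol ethers.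

Step 9
Reactants: 13 luteolin
Product: 14 5,7-bis(benzyloxy)-2-[3,4-bis(benzyloxy)phenyl]-4H-chromen-4-one
Conditions: BnBr (6 equiv), K2CO3, Bu4NI (cat.), DMF, 80 °C
Reagents that add atoms: benzyl bromide, BrCc1ccccc1
Why: Williamson ether synthesis under forcing conditions should also benzylate the chelated 5-OH.

Step 10
Reactants: 14 5,7-bis(benzyloxy)-2-[3,4-bis(benzyloxy)phenyl]-4H-chromen-4-one
Product: 15 5,7-bis(benzyloxy)-2-[3,4-bis(benzyloxy)phenyl]-8-iodo-4H-chromen-4-one
Conditions: NIS, CF3CO2H (cat.), CH2Cl2/MeCN, 0 °C → rt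
Reagents that add atoms: N-iodosuccinimide, O=C1CCC(=O)N1I
Why: Electrophilic aromatic iodination: in 5,7-dialkoxyflavones C8 (para to the 5-alkoxy group, ortho to the 7-alkoxy group) is the usual site of halogenation, and the catechol ring is deactivated by conjugation with the pyranone.

Step 11
Reactants: 15 5,7-bis(benzyloxy)-2-[3,4-bis(benzyloxy)phenyl]-8-iodo-4H-chromen-4-one
Product: 16 5,7-bis(benzyloxy)-2-[3,4-bis(benzyloxy)phenyl]-8-(4,4,5,5-tetramethyl-1,3,2-dioxaborolan-2-yl)-4H-chromen-4-one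
Conditions: B2pin2, PdCl2(dppf), KOAc, 1,4-dioxane, 90 °C
Reagents that add atoms: bis(pinacolato)diboron, CC1(C)OB(OC1(C)C)B1OC(C)(C)C(C)(C)O1
Why: Miyaura borylation: oxidative addition of zerovalent palladium into the aryl iodide, acetate-assisted transmetalation with the diboron reagent and reductive elimination, as used for 8-iodoflavones.

Step 12
Reactants: 12 (1aS,6bS)-bromoaryl siloxycyclopropane; 16 flavone 8-boronate (1.3 equiv)
Product: 17 (1aS,6bS)-4,6-bis(benzyloxy)-1a-{4,5-bis(benzyloxy)-2-[5,7-bis(benzyloxy)-2-(3,4-bis(benzyloxy)phenyl)-4-oxo-4H-chromen-8-yl]phenyl}-6b-[(tert-butyldimethylsilyl)oxy]-1a,6b-dihydro-1H-cyclopropa[b][1]benzofuran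
Conditions: Pd(OAc)2, SPhos, K3PO4, toluene/H2O, 80 °C
Reagents that add atoms: none
Why: Suzuki–Miyaura coupling with a bulky biarylphosphine should form the tri-ortho-substituted biaryl; the silyl-protected cyclopropane has no enolisable or base-labile site, so both stereocentres pass through the basic coupling unchanged.

Step 13
Reactants: 17 (1aS,6bS)-biaryl siloxycyclopropane
Product: 19 (2R)-5,7-bis(benzyloxy)-2-{4,5-bis(benzyloxy)-2-[5,7-bis(benzyloxy)-2-(3,4-bis(benzyloxy)phenyl)-4-oxo-4H-chromen-8-yl]phenyl}-2,3-dihydro-4H-chromen-4-one, via tetrabutylammonium cyclopropanolate 18 (not isolated)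
Conditions: TBAF (1.2 equiv), THF/H2O 9:1, −20 → 0 °C; AcOH quench at −20 °C
Reagents that add atoms: none
Why: Fluoride removes the silyl group and the free C6b alkoxide 18 collapses to the C4 carbonyl while the shared C1a–C6b bond breaks, the charge building up on C1a, which is benzylic to ring B and bound to the ring oxygen, and being taken up by a proton from water as the bond breaks. The closest known reaction type is the base-induced ring opening of 2-arylcyclopropanols to β-aryl ketones, which cleaves the bond to the benzylic carbon and protonates it with inversion, combined with fluoride-triggered opening of siloxycyclopropanes. No ring bond is formed: ring C arises by scission of the zero-atom bridge of the 2-oxabicyclo[3.1.0]hexane, so that the five-membered oxygen ring takes in the cyclopropane CH2 as C3 and becomes six-membered. The one stereocentre that remains, C2, is controlled by C1a of the cyclopropane (set in step 8): the proton enters at the exposed back lobe of the breaking bond, the front side lying inside the new ring, so (1aS) should become (2R). The step needs internal instead of external cyclopropane bond cleavage, secured by the aryl group and the oxygen on C1a and by the larger strain relief, and it needs the product to escape base-induced retro-oxa-Michael opening, for which the low temperature, the protic medium and the acetic acid quench are chosen.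

Step 14
Reactants: 19 (2R)-flavanone–flavone octabenzyl ether
Product: 20 (2R)-2-{2-[2-(3,4-dihydroxyphenyl)-5,7-dihydroxy-4-oxo-4H-chromen-8-yl]-4,5-dihydroxyphenyl}-5,7-dihydroxy-2,3-dihydro-4H-chromen-4-one (target)
Conditions: H2 (1 atm), Pd(OH)2 on carbon, THF/MeOH, rt
Reagents that add atoms: none
Why: Hydrogenolysis of the eight benzyl ethers under neutral conditions; the flavone enone and the aryl ketone are slow to reduce at 1 atm, and the neutral medium leaves C2 untouched.

**Compound list**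

1 | 3,4-dihydroxyphenylacetic acid | OC(=O)Cc1ccc(O)c(O)c1 | starting material
2 | benzyl 2-[3,4-bis(benzyloxy)phenyl]acetate | O=C(OCc1ccccc1)Cc1ccc(OCc2ccccc2)c(OCc2ccccc2)c1 | intermediate
3 | benzyl 2-[4,5-bis(benzyloxy)-2-bromophenyl]acetate | O=C(OCc1ccccc1)Cc1cc(OCc2ccccc2)c(OCc2ccccc2)cc1Br | intermediate
4 | lithium enolate of 3 | [Li+].[O-]C(OCc1ccccc1)=Cc1cc(OCc2ccccc2)c(OCc2ccccc2)cc1Br | intermediate
5 | benzyl 2-bromo-2-[4,5-bis(benzyloxy)-2-bromophenyl]acetate (racemic) | O=C(OCc1ccccc1)C(Br)c1cc(OCc2ccccc2)c(OCc2ccccc2)cc1Br | intermediate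
6 | 3,5-bis(benzyloxy)phenol | Oc1cc(OCc2ccccc2)cc(OCc2ccccc2)c1 | starting material
7 | benzyl 2-[4,5-bis(benzyloxy)-2-bromophenyl]-2-[3,5-bis(benzyloxy)phenoxy]acetate (racemic) | O=C(OCc1ccccc1)C(Oc1cc(OCc2ccccc2)cc(OCc2ccccc2)c1)c1cc(OCc2ccccc2)c(OCc2ccccc2)cc1Br | intermediate
8 | 2-[4,5-bis(benzyloxy)-2-bromophenyl]-2-[3,5-bis(benzyloxy)phenoxy]acetic acid (racemic) | OC(=O)C(Oc1cc(OCc2ccccc2)cc(OCc2ccccc2)c1)c1cc(OCc2ccccc2)c(OCc2ccccc2)cc1Br | intermediate
9 | mixed anhydride of 8 with trifluoroacetic acid | O=C(OC(=O)C(F)(F)F)C(Oc1cc(OCc2ccccc2)cc(OCc2ccccc2)c1)c1cc(OCc2ccccc2)c(OCc2ccccc2)cc1Br | intermediate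
10 | 4,6-bis(benzyloxy)-2-[4,5-bis(benzyloxy)-2-bromophenyl]-1-benzofuran-3(2H)-one (racemic, enolisable) | O=C1C(c2cc(OCc3ccccc3)c(OCc3ccccc3)cc2Br)Oc2cc(OCc3ccccc3)cc(OCc3ccccc3)c21 | intermediate
11 | {[4,6-bis(benzyloxy)-2-(4,5-bis(benzyloxy)-2-bromophenyl)-1-benzofuran-3-yl]oxy}(tert-butyl)dimethylsilane | CC(C)(C)[Si](C)(C)Oc1c(-c2cc(OCc3ccccc3)c(OCc3ccccc3)cc2Br)oc2cc(OCc3ccccc3)cc(OCc3ccccc3)c12 | intermediate
12 | (1aS,6bS)-4,6-bis(benzyloxy)-1a-[4,5-bis(benzyloxy)-2-bromophenyl]-6b-[(tert-butyldimethylsilyl)oxy]-1a,6b-dihydro-1H-cyclopropa[b][1]benzofuran | C1[C@@]2(c3cc(OCc4ccccc4)c(OCc4ccccc4)cc3Br)Oc3cc(OCc4ccccc4)cc(OCc4ccccc4)c3[C@@]12O[Si](C)(C)C(C)(C)C | intermediate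
13 | luteolin | O=c1cc(-c2ccc(O)c(O)c2)oc2cc(O)cc(O)c12 | starting material
14 | 5,7-bis(benzyloxy)-2-[3,4-bis(benzyloxy)phenyl]-4H-chromen-4-one | O=c1cc(-c2ccc(OCc3ccccc3)c(OCc3ccccc3)c2)oc2cc(OCc3ccccc3)cc(OCc3ccccc3)c12 | intermediate
15 | 5,7-bis(benzyloxy)-2-[3,4-bis(benzyloxy)phenyl]-8-iodo-4H-chromen-4-one | O=c1cc(-c2ccc(OCc3ccccc3)c(OCc3ccccc3)c2)oc2c(I)c(OCc3ccccc3)cc(OCc3ccccc3)c12 | intermediate
16 | 5,7-bis(benzyloxy)-2-[3,4-bis(benzyloxy)phenyl]-8-(4,4,5,5-tetramethyl-1,3,2-dioxaborolan-2-yl)-4H-chromen-4-one | O=c1cc(-c2ccc(OCc3ccccc3)c(OCc3ccccc3)c2)oc2c(B3OC(C)(C)C(C)(C)O3)c(OCc3ccccc3)cc(OCc3ccccc3)c12 | intermediate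
17 | (1aS,6bS)-4,6-bis(benzyloxy)-1a-{4,5-bis(benzyloxy)-2-[5,7-bis(benzyloxy)-2-(3,4-bis(benzyloxy)phenyl)-4-oxo-4H-chromen-8-yl]phenyl}-6b-[(tert-butyldimethylsilyl)oxy]-1a,6b-dihydro-1H-cyclopropa[b][1]benzofuran | C1[C@@]2(c3cc(OCc4ccccc4)c(OCc4ccccc4)cc3-c3c(OCc4ccccc4)cc(OCc4ccccc4)c4c(=O)cc(-c5ccc(OCc6ccccc6)c(OCc6ccccc6)c5)oc34)Oc3cc(OCc4ccccc4)cc(OCc4ccccc4)c3[C@@]12O[Si](C)(C)C(C)(C)C | intermediate
18 | tetrabutylammonium (1aS,6bS)-cyclopropanolate formed from 17 by loss of the silyl group | C1[C@@]2(c3cc(OCc4ccccc4)c(OCc4ccccc4)cc3-c3c(OCc4ccccc4)cc(OCc4ccccc4)c4c(=O)cc(-c5ccc(OCc6ccccc6)c(OCc6ccccc6)c5)oc34)Oc3cc(OCc4ccccc4)cc(OCc4ccccc4)c3[C@@]12[O-].CCCC[N+](CCCC)(CCCC)CCCC | intermediate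
19 | (2R)-5,7-bis(benzyloxy)-2-{4,5-bis(benzyloxy)-2-[5,7-bis(benzyloxy)-2-(3,4-bis(benzyloxy)phenyl)-4-oxo-4H-chromen-8-yl]phenyl}-2,3-dihydro-4H-chromen-4-one | O=C1C[C@H](c2cc(OCc3ccccc3)c(OCc3ccccc3)cc2-c2c(OCc3ccccc3)cc(OCc3ccccc3)c3c(=O)cc(-c4ccc(OCc5ccccc5)c(OCc5ccccc5)c4)oc23)Oc2cc(OCc3ccccc3)cc(OCc3ccccc3)c21 | intermediate
20 | (2R)-2-{2-[2-(3,4-dihydroxyphenyl)-5,7-dihydroxy-4-oxo-4H-chromen-8-yl]-4,5-dihydroxyphenyl}-5,7-dihydroxy-2,3-dihydro-4H-chromen-4-one | O=C1C[C@H](c2cc(O)c(O)cc2-c2c(O)cc(O)c3c(=O)cc(-c4ccc(O)c(O)c4)oc23)Oc2cc(O)cc(O)c21 | target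

**Step count and risks**

Total steps: 14. Longest linear sequence: 11 (steps 1–8, 12, 13, 14); the luteolin branch (steps 9–11) joins at step 12.

Steps most likely to fail:

1. Step 8. The risk is poor facial discrimination on a tetrasubstituted enol ether whose ether oxygens can direct a ligand-free background carbenoid, or sluggish CH2 transfer to the benzofuran C2=C3 bond. The fallback uses known chemistry, sets out from 11 and returns at 12. Ligand-free Simmons–Smith cyclopropanation with Et2Zn/CH2I2 (CH2Cl2, 0 °C → rt), standard for silyl enol ethers, should give the racemic siloxycyclopropane F1. Preparative chromatography on a polysaccharide-based chiral stationary phase should then separate 12 from its (1aR,6bR) enantiomer F2.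

2. Step 13. The risk is leakage of configuration, either by planarisation of the benzylic carbanion before protonation or by base-induced retro-oxa-Michael opening of the flavanone once formed; cleavage of the external C6b–CH2 bond is a second possible failure. The fallback sets out from 17 and returns at 19, and gives up the stereospecific relay. Excess TBAF in THF at 40 °C should take 17 through the flavanone into the ring-opened (E)-2′-hydroxychalcone F3. NaOAc in refluxing EtOH should reclose it by oxa-Michael addition to the racemic flavanone F4 (classical chalcone–flavanone isomerisation). Preparative chiral HPLC should then deliver 19 and leave the (2S) enantiomer F5.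

3. Step 12. The risk is protodeboronation of the di-ortho-oxygenated flavone boronate outrunning a slow transmetalation to the hindered arylpalladium bromide, with possible attack of that intermediate on the neighbouring cyclopropane. The fallback sets out from 12 and returns at 17, with the polarity of the partners reversed. Miyaura borylation of 12 (B2pin2, PdCl2(dppf), KOAc, dioxane, 90 °C) should give the cyclopropane aryl boronate F6. This is coupled with iodide 15 (Pd(OAc)2, SPhos, K3PO4, toluene/H2O), so that the labile boronate 16 and step 11 are not needed.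

Further compounds
F1 | step 8 | racemic 4,6-bis(benzyloxy)-1a-[4,5-bis(benzyloxy)-2-bromophenyl]-6b-[(tert-butyldimethylsilyl)oxy]-1a,6b-dihydro-1H-cyclopropa[b][1]benzofuran | C1C2(c3cc(OCc4ccccc4)c(OCc4ccccc4)cc3Br)Oc3cc(OCc4ccccc4)cc(OCc4ccccc4)c3C12O[Si](C)(C)C(C)(C)C
F2 | step 8 | (1aR,6bR) enantiomer of 12 | C1[C@]2(c3cc(OCc4ccccc4)c(OCc4ccccc4)cc3Br)Oc3cc(OCc4ccccc4)cc(OCc4ccccc4)c3[C@]12O[Si](C)(C)C(C)(C)C
F3 | step 13 | (E)-1-[2,4-bis(benzyloxy)-6-hydroxyphenyl]-3-{4,5-bis(benzyloxy)-2-[5,7-bis(benzyloxy)-2-(3,4-bis(benzyloxy)phenyl)-4-oxo-4H-chromen-8-yl]phenyl}prop-2-en-1-one | O=C(/C=C/c1cc(OCc2ccccc2)c(OCc2ccccc2)cc1-c1c(OCc2ccccc2)cc(OCc2ccccc2)c2c(=O)cc(-c3ccc(OCc4ccccc4)c(OCc4ccccc4)c3)oc12)c1c(O)cc(OCc2ccccc2)cc1OCc1ccccc1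
F4 | step 13 | racemic 5,7-bis(benzyloxy)-2-{4,5-bis(benzyloxy)-2-[5,7-bis(benzyloxy)-2-(3,4-bis(benzyloxy)phenyl)-4-oxo-4H-chromen-8-yl]phenyl}-2,3-dihydro-4H-chromen-4-one | O=C1CC(c2cc(OCc3ccccc3)c(OCc3ccccc3)cc2-c2c(OCc3ccccc3)cc(OCc3ccccc3)c3c(=O)cc(-c4ccc(OCc5ccccc5)c(OCc5ccccc5)c4)oc23)Oc2cc(OCc3ccccc3)cc(OCc3ccccc3)c21
F5 | step 13 | (2S) enantiomer of 19 | O=C1C[C@@H](c2cc(OCc3ccccc3)c(OCc3ccccc3)cc2-c2c(OCc3ccccc3)cc(OCc3ccccc3)c3c(=O)cc(-c4ccc(OCc5ccccc5)c(OCc5ccccc5)c4)oc23)Oc2cc(OCc3ccccc3)cc(OCc3ccccc3)c21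
F6 | step 12 | (1aS,6bS)-4,6-bis(benzyloxy)-1a-[4,5-bis(benzyloxy)-2-(4,4,5,5-tetramethyl-1,3,2-dioxaborolan-2-yl)phenyl]-6b-[(tert-butyldimethylsilyl)oxy]-1a,6b-dihydro-1H-cyclopropa[b][1]benzofuran | C1[C@@]2(c3cc(OCc4ccccc4)c(OCc4ccccc4)cc3B3OC(C)(C)C(C)(C)O3)Oc3cc(OCc4ccccc4)cc(OCc4ccccc4)c3[C@@]12O[Si](C)(C)C(C)(C)C
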